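Start from the green run at 15.0 min, which holds J 71.7 % and Q 0.8 % of the charge. Call the remainder, neither Q nor J, the missing share (the mass-balance gap): here it is 27.5 %.

| setting | red | green | flask |
|---|---|---|---|
| Q | 0.80 M | 0.80 M | 0.80 M |
| G | 160 mM (held) | 160 mM (held) | 160 mM (held) |
| E | 2.8 mol% | 4.2 mol% | 2.8 mol% |
| remark | the very flask that is asked about, followed so far | run made earlier |  |
| time |  |  | 15 min |

- red (time / s: J / %, Q / %): 10.0: 0.6, 98.7; 12.0: 0.7, 98.2; 20.0: 0.8, 95.8; 30.0: 2.2, 94.0; 40.0: 3.8, 91.1; 60.0: 6.7, 85.3; 80.0: 10.3, 80.9
- green (time / min: J / %, Q / %): 1.33: 12.2, 78.7; 2.00: 18.6, 68.4; 3.00: 28.2, 54.4; 4.00: 37.1, 41.2; 6.00: 51.7, 22.4; 10.0: 67.4, 4.3; 15.0: 71.7, 0.8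

(readings scatter by 0.3 percentage points)

- what was read earlier has a scatter of 0.3 percentage points, one standard deviation
- at the start none of G is in solution

- J at 15 min, in percent of the Q charged
- the change that raises the amount of J at 15 min, in percent of the Q charged most ("none" if none brings more than 2 percentage points) (south / west / south-east / none)
- amount of J at 15 min, in percent of the Q charged, after west

- south: doubling the transfer coefficient of G, all else as stated
- west: doubling the amount of E, all else as stated
- south-east: doubling the saturation concentration of G, all else as stated

Now compare the runs at one clock reading. Red misses 8.80 % at 80.0 s and green misses 9.10 % at 1.33 min, although green holds 1.50 times the E. So treat the share as a leak from Q that runs by the clock. Dividing red's share by its time and its mean Q gives a reading of 0.0730 min⁻¹.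

Next take two extreme versions of red at 15 min. In one, E removes Q before the leak starts, so the missing share is zero and J is the charge minus any Q left. In the other, E makes no J and the leak runs unopposed, so the missing share reaches 66.5 %.

Green marks a point between them. Red made less J than green at that early reading, so its Q lingers and leaks longer. Expect a missing share above green's, which puts my own reckoning of J below 72.5 %.

The forecast gives 70.8 %, then 71.8 % after west, and picks south-east, reasoning that “More dissolved G should improve selectivity”.

The flask gives J 68.0 % with Q 1.5 % left, 73.3 % after west, and south-east as the best change, gaining 12 percentage points.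

G ⇌ D, rate k1*(csat - [D]) (kL = 0.0130 s⁻¹); 2 E ⇌ L, settled at all times (K = 17.0 M⁻¹); Q + D + E → E + J (k = 2.75 M⁻² s⁻¹); Q ⇌ X (K = 7.87, k = 0.00133 s⁻¹) Its missing share is 30.5 %, larger than green's, and it stands as X at 30.5 %. Repeat the reckoning on the neighbour flask with 1.1 mol% of E: it holds less E than the flask, so expect a larger share. That neighbour flask gives J 55.3 % and Q 5.89 %, so its missing share is 38.8 %, and its X stands at 38.8 %.

The data are calculated for substances that don't exist; scatter was added.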